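The synthesis rests on making ring A last by ring enlargement. In the target, C2 is a plain methylene of ring A lying between the oxygen-bearing C1 and C3, and C1 is attached to the quaternary C10; C2 can therefore be inserted into the C1–C3 bond of a cyclopentanone. One operation, Lewis acid-promoted homologation with trimethylsilyldiazomethane, forms C1–C2 and C2–C3 and turns a five-membered ring into ring A with the C1 carbonyl in place for reduction and acetylation. Its precursor is a trans-fused hydrindan-1-one that already carries the C4 methyl and methyl ester, the C8 methylidene, the C9 silyloxyethyl arm and all four permanent stereocentres (C4, C5, C9, C10).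

Key step: step 14

Remark: atoms keep their target numbers throughout (ring A = C1–C5 and C10, ring B = C5–C10, C17 = exocyclic methylene, C19 = ester carbon, C20 = methyl on C10); in the early intermediates the five-membered ring is C1–C3–C4–C5–C10 and C2 appears only in step 14. Reagent 2 is taken as the commercial THF solution.

Step 1
Reactants: 1 2-methylcyclopent-2-en-1-one; 2 [2-(1,3-dioxan-2-yl)ethyl]magnesium bromide; 3 3-iodoprop-1-ene
Product: 5 (2S,3R)-3-[2-(1,3-dioxan-2-yl)ethyl]-2-methyl-2-(prop-2-en-1-yl)cyclopentan-1-one, via bromomagnesium enolate 4 (not isolated)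
Conditions: Cu(OTf)2 (3 mol %), enantiopure hydroxyalkyl-imidazolinium chloride (NHC precursor, 4 mol %), Et2O/THF, 0 °C; then 3, DMPU, 0 °C → rt
Reagents that add atoms: none
Why: Copper-catalysed asymmetric conjugate addition of a Grignard reagent to the α-methyl enone sets C5 under ligand control, and C-allylation of the resulting magnesium enolate anti to the new C5 arm (tandem Michael addition–enolate alkylation) sets C10 with the two arms trans, as the trans ring fusion requires.

Step 2
Reactants: 5 allyl ketone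
Product: 7 (4R,5S)-4-[2-(1,3-dioxan-2-yl)ethyl]-5-methyl-5-(prop-2-en-1-yl)cyclopent-2-en-1-one, via silyl enol ether 6 (not isolated)
Conditions: LiN(iPr)2, THF, −78 °C; Me3SiCl; then Pd(OAc)2 (10 mol %), O2 (1 atm), DMSO, rt
Reagents that add atoms: none
Why: C10 is quaternary, so enolisation can only go towards C3, and Saegusa–Ito oxidation of the regiodefined silyl enol ether should give the C3=C4 enone.

Step 3
Reactants: 7 C3=C4 enone
Product: 8 3-[2-(1,3-dioxan-2-yl)ethyl]-2-methyl-2-(prop-2-en-1-yl)-4-[tris(methylsulfanyl)methyl]cyclopentan-1-one (C(SMe)3 on C4 trans to the C5 arm)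
Conditions: HC(SMe)3, n-BuLi, THF, −78 °C; then 7, −78 °C; H2O
Reagents that add atoms: tris(methylsulfanyl)methane, CSC(SC)SC
Why: Tris(methylsulfanyl)methyllithium is a soft methoxycarbonyl-anion equivalent that adds 1,4 to cyclopentenones (Michael addition) anti to the C5 arm, and the C4 configuration does not matter because C4 becomes planar again in step 5.

Step 4
Reactants: 8 trithioorthoester ketone
Product: 9 methyl 2-[2-(1,3-dioxan-2-yl)ethyl]-3-methyl-4-oxo-3-(prop-2-en-1-yl)cyclopentane-1-carboxylate (ester on C4 trans to the C5 arm)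
Conditions: HgCl2, HgO, MeOH/H2O (12:1), rt
Reagents that add atoms: methanol, CO; water, O
Why: Thiophilic, mercury-assisted methanolysis of a trithioorthoester gives the methyl ester under buffered conditions that should spare the dioxane acetal and the terminal alkene.

Step 5
Reactants: 9 γ-keto ester
Product: 11 methyl (4S,5S)-5-[2-(1,3-dioxan-2-yl)ethyl]-4-methyl-3-oxo-4-(prop-2-en-1-yl)cyclopent-1-ene-1-carboxylate, via silyl enol ether 10 (not isolated)
Conditions: LiN(iPr)2, THF, −78 °C; Me3SiCl; then Pd(OAc)2 (10 mol %), O2 (1 atm), DMSO, rt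
Reagents that add atoms: none
Why: The ketone α-position C3 is deprotonated faster than the ester α-position C4, and Saegusa–Ito oxidation with β-hydride loss from C4 should give the C3=C4 enone that carries the ester on C4.

Step 6
Reactants: 11 enone ester
Product: 12 methyl (1R,2S,3S)-2-[2-(1,3-dioxan-2-yl)ethyl]-1,3-dimethyl-4-oxo-3-(prop-2-en-1-yl)cyclopentane-1-carboxylate
Conditions: Me2CuLi (from CuI and 2 MeLi), Et2O, −78 → −20 °C; H2O
Reagents that add atoms: lithium dimethylcuprate, [Li+].C[Cu-]C
Why: Cuprate 1,4-addition takes place β to the ketone at C4 and anti to the adjacent C5 arm (conjugate addition to a γ-substituted cyclopentenone), which creates the quaternary C4 with its methyl trans and its ester cis to the C5 arm, as in the target.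

Step 7
Reactants: 12 allyl keto ester
Product: 13 methyl (1R,2S,3S)-2-[2-(1,3-dioxan-2-yl)ethyl]-1,3-dimethyl-4-oxo-3-[(1E)-prop-1-en-1-yl]cyclopentane-1-carboxylate
Conditions: RuHCl(CO)(PPh3)3 (5 mol %), toluene, 80 °C
Reagents that add atoms: none
Why: Ruthenium hydride-catalysed alkene isomerisation (hydrometalation/β-hydride elimination) moves the terminal double bond by one position to the more stable 1-propenyl group and stops there because C10 is quaternary, and the alkene geometry is immaterial for step 9.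

Step 8
Reactants: 13 propenyl acetal
Product: 14 methyl (1R,2S,3S)-1,3-dimethyl-4-oxo-2-(3-oxopropyl)-3-[(1E)-prop-1-en-1-yl]cyclopentane-1-carboxylate
Conditions: 2 M aq. HCl, THF, 40 °C
Reagents that add atoms: water, O
Why: Acid-catalysed acetal hydrolysis frees the C8 aldehyde while the hindered ketone, the methyl ester and the internal alkene are inert to dilute aqueous acid.

Step 9
Reactants: 14 propenyl aldehyde
Product: 15 methyl 4-ethenyl-5-hydroxy-1,3a-dimethyl-3-oxooctahydro-1H-indene-1-carboxylate (trans-fused, C4, C5 and C10 as in 12, epimers at C8 and C9)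
Conditions: Me2AlCl (1.5 equiv), CH2Cl2, −78 → 0 °C; then 1 M HCl
Reagents that add atoms: none
Why: A Lewis acid-promoted intramolecular carbonyl–ene reaction of a 6-enal (the citronellal-to-isopulegol type) joins C8 to C9 with transfer of a C12 hydrogen and closes ring B trans-fused because the two arms are trans on the cyclopentane, and the C8 and C9 configurations formed here are removed or equilibrated in steps 12 and 13.

Step 10
Reactants: 15 ene adduct
Product: 17 methyl 5-hydroxy-4-(2-hydroxyethyl)-1,3a-dimethyl-3-oxooctahydro-1H-indene-1-carboxylate (same stereochemical description as 15), via organoborane 16 (not isolated)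
Conditions: 9-BBN (2.2 equiv), THF, 0 °C → rt; then NaOH, H2O2, 0 °C
Reagents that add atoms: hydrogen peroxide, OO
Why: Anti-Markovnikov hydroboration–oxidation of the monosubstituted vinyl group gives the primary C12 alcohol, the neopentyl C1 ketone being reduced only slowly by 9-BBN, and any C1 alcohol that does form is returned to the ketone in step 12.

Step 11
Reactants: 17 diol
Product: 18 methyl 4-{2-[tert-butyl(diphenyl)silyl]oxyethyl}-5-hydroxy-1,3a-dimethyl-3-oxooctahydro-1H-indene-1-carboxylate
Conditions: t-BuPh2SiCl, imidazole, CH2Cl2, 0 °C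
Reagents that add atoms: tert-butyl(chloro)diphenylsilane, CC(C)(C)[Si](Cl)(c1ccccc1)c1ccccc1
Why: Silyl ether formation with the bulky chlorosilane is selective for the primary C12 hydroxyl over the hindered secondary C8 hydroxyl.

Step 12
Reactants: 18 C8 alcohol
Product: 19 methyl 4-{2-[tert-butyl(diphenyl)silyl]oxyethyl}-1,3a-dimethyl-3,5-dioxooctahydro-1H-indene-1-carboxylate (C9 epimerisable)
Conditions: Dess–Martin periodinane, NaHCO3, CH2Cl2, rt
Reagents that add atoms: none
Why: Dess–Martin oxidation converts the C8 carbinol into the ketone under buffered conditions that leave the silyl ether and the ester alone.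

Step 13
Reactants: 19 C1,C8-diketone
Product: 20 key-step precursor methyl (1R,3aS,4R,7aS)-4-{2-[tert-butyl(diphenyl)silyl]oxyethyl}-1,3a-dimethyl-5-methylidene-3-oxooctahydro-1H-indene-1-carboxylate
Conditions: Ph3PCH3Br, KOtBu, THF, 0 °C → rt
Reagents that add atoms: methyltriphenylphosphonium bromide, C[P+](c1ccccc1)(c1ccccc1)c1ccccc1.[Br-]
Why: Wittig methylenation should occur at the C8 cyclohexanone and not at the C1 carbonyl, which is shielded by quaternary C10 and neopentyl C3 like a camphor-type ketone, while the basic medium equilibrates C9 through the C8 enolate to the equatorial arm (cis to the C10 methyl) before olefination fixes it.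

Step 14
Reactants: 20 trans-hydrindan-1-one precursor; 21 trimethylsilyldiazomethane
Product: 23 methyl (1R,4aS,5R,8aS)-5-{2-[tert-butyl(diphenyl)silyl]oxyethyl}-1,4a-dimethyl-6-methylidene-4-oxodecahydronaphthalene-1-carboxylate, via alpha-silyl ketone 22 (not isolated)
Conditions: AlMe3 (1.2 equiv), CH2Cl2, −78 °C; 21 (1.5 equiv), −78 → −20 °C; then 1 M HCl, THF, rt
Reagents that add atoms: none
Why: AlMe3 activates the C1 carbonyl, the diazo carbon of 21 adds to C1 from the face opposite the C10 methyl and the C4 ester, and in the resulting aluminium alkoxide the C1–C3 bond shifts to that carbon antiperiplanar to the departing N2, so the new carbon becomes C2 and both C1–C2 and C2–C3 are formed. The closest established reaction type is the Lewis acid-promoted diazoalkane homologation of cyclic ketones, as applied to the D-ring ketone of 17-oxo steroids, which sits in the same trans-fused, α-quaternary setting. Ring A is not closed by a cyclisation: it arises by one-carbon ring enlargement (1,2-alkyl shift) of the existing cyclopentanone, assisted by release of trans-hydrindanone strain. No permanent stereocentre is created, because the silyl-bearing C2 of 22 loses silicon on acidic work-up (protodesilylation) and C4, C5, C9 and C10 are not touched. The selectivity needed is regiochemical, migration of the secondary C3 instead of quaternary C10, and it is secured by the bulky trimethylsilyl group, which keeps away from the C10 substituents in the addition and migration steps and also blocks a second homologation of 22; the ester, exocyclic alkene and silyl ether are inert to AlMe3 at low temperature.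

Step 15
Reactants: 23 ring-expanded C1 ketone
Product: 24 methyl (1R,4S,4aS,5R,8aS)-5-{2-[tert-butyl(diphenyl)silyl]oxyethyl}-4-hydroxy-1,4a-dimethyl-6-methylidenedecahydronaphthalene-1-carboxylate
Conditions: NaBH4, MeOH, −20 → 0 °C
Reagents that add atoms: none
Why: Borohydride 1,2-reduction delivers hydride axially, on the face opposite the axial C10 methyl, and so should give the equatorial C1 alcohol cis to C20 as in the target, while the hindered axial ester is not reduced.

Step 16
Reactants: 24 C1 alcohol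
Product: 25 methyl (1R,4S,4aS,5R,8aS)-4-(acetyloxy)-5-{2-[tert-butyl(diphenyl)silyl]oxyethyl}-1,4a-dimethyl-6-methylidenedecahydronaphthalene-1-carboxylate
Conditions: Ac2O, pyridine, DMAP (cat.), CH2Cl2, rt
Reagents that add atoms: acetic anhydride, CC(=O)OC(C)=O
Why: DMAP-catalysed acylation esterifies the hindered equatorial secondary alcohol without affecting any other group.

Step 17
Reactants: 25 silyl ether acetate
Product: 26 methyl (1R,4S,4aS,5R,8aS)-4-(acetyloxy)-5-(2-hydroxyethyl)-1,4a-dimethyl-6-methylidenedecahydronaphthalene-1-carboxylate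
Conditions: Bu4NF, AcOH, THF, rt
Reagents that add atoms: none
Why: Fluoride-mediated desilylation frees the C12 alcohol, and the acetic acid buffer keeps the medium from cleaving or shifting the C1 acetate.

Step 18
Reactants: 26 C12 alcohol
Product: 27 methyl (1R,4S,4aS,5R,8aS)-4-(acetyloxy)-1,4a-dimethyl-6-methylidene-5-(2-oxoethyl)decahydronaphthalene-1-carboxylate
Conditions: Dess–Martin periodinane, NaHCO3, CH2Cl2, 0 °C → rt
Reagents that add atoms: none
Why: Dess–Martin oxidation gives the C12 aldehyde under buffered, non-epimerising conditions.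

Step 19
Reactants: 27 C12 aldehyde; 28 2-(triphenyl-λ5-phosphanylidene)propanal
Product: 29 methyl (1R,4S,4aS,5R,8aS)-4-(acetyloxy)-1,4a-dimethyl-5-[(2E)-3-methyl-4-oxobut-2-en-1-yl]-6-methylidenedecahydronaphthalene-1-carboxylate
Conditions: toluene, 80 °C
Reagents that add atoms: none
Why: Wittig olefination with a stabilised ylide is E-selective and reacts with the aliphatic aldehyde much faster than with the conjugated, α-branched enal that it produces.

Step 20
Reactants: 29 (E)-2-methyl enal
Product: 30 target, methyl (1R,4S,4aS,5R,8aS)-4-(acetyloxy)-1,4a-dimethyl-6-methylidene-5-[(2E)-3-methylpenta-2,4-dien-1-yl]decahydronaphthalene-1-carboxylate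
Conditions: Ph3PCH3Br, KOtBu, THF, −78 → 0 °C
Reagents that add atoms: methyltriphenylphosphonium bromide, C[P+](c1ccccc1)(c1ccccc1)c1ccccc1.[Br-]
Why: Wittig methylenation of the enal carbonyl (1,2-addition of the non-stabilised ylide) completes the diene without touching the trisubstituted (E)-alkene, and at low temperature the acetate and the hindered ester react far more slowly than the aldehyde.

Compound list
1 | 2-methylcyclopent-2-en-1-one | CC1=CCCC1=O | starting material
2 | [2-(1,3-dioxan-2-yl)ethyl]magnesium bromide | Br[Mg]CCC1OCCCO1 | starting material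
3 | 3-iodoprop-1-ene (allyl iodide) | C=CCI | starting material
4 | bromomagnesium enolate (C1–OMgBr, C1=C10) of 3-[2-(1,3-dioxan-2-yl)ethyl]-2-methylcyclopentanone, C5 as in 5 | O1CCCOC1CC[C@H]2C(C)=C(O[Mg]Br)CC2 | intermediate
5 | (2S,3R)-3-[2-(1,3-dioxan-2-yl)ethyl]-2-methyl-2-(prop-2-en-1-yl)cyclopentan-1-one | O1CCCOC1CC[C@H]2[C@@](CC=C)(C)C(=O)CC2 | intermediate
6 | trimethylsilyl enol ether of 5 (C1–OSiMe3, C1=C3) | O1CCCOC1CC[C@H]2[C@@](CC=C)(C)C(O[Si](C)(C)C)=CC2 | intermediate
7 | (4R,5S)-4-[2-(1,3-dioxan-2-yl)ethyl]-5-methyl-5-(prop-2-en-1-yl)cyclopent-2-en-1-one | O1CCCOC1CC[C@H]2[C@@](CC=C)(C)C(=O)C=C2 | intermediate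
8 | 3-[2-(1,3-dioxan-2-yl)ethyl]-2-methyl-2-(prop-2-en-1-yl)-4-[tris(methylsulfanyl)methyl]cyclopentan-1-one, C(SMe)3 trans to the neighbouring arm, other centres as in 5 | O1CCCOC1CC[C@H]2[C@@](CC=C)(C)C(=O)C[C@@H]2C(SC)(SC)SC | intermediate
9 | methyl 2-[2-(1,3-dioxan-2-yl)ethyl]-3-methyl-4-oxo-3-(prop-2-en-1-yl)cyclopentane-1-carboxylate, ester trans to the neighbouring arm, other centres as in 5 | O1CCCOC1CC[C@H]2[C@@](CC=C)(C)C(=O)C[C@@H]2C(=O)OC | intermediate
10 | trimethylsilyl enol ether of 9 (C1–OSiMe3, C1=C3) | O1CCCOC1CC[C@H]2[C@@](CC=C)(C)C(O[Si](C)(C)C)=C[C@@H]2C(=O)OC | intermediate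
11 | methyl (4S,5S)-5-[2-(1,3-dioxan-2-yl)ethyl]-4-methyl-3-oxo-4-(prop-2-en-1-yl)cyclopent-1-ene-1-carboxylate | O1CCCOC1CC[C@H]2[C@@](CC=C)(C)C(=O)C=C2C(=O)OC | intermediate
12 | methyl (1R,2S,3S)-2-[2-(1,3-dioxan-2-yl)ethyl]-1,3-dimethyl-4-oxo-3-(prop-2-en-1-yl)cyclopentane-1-carboxylate | O1CCCOC1CC[C@H]2[C@@](CC=C)(C)C(=O)C[C@@]2(C)C(=O)OC | intermediate
13 | methyl (1R,2S,3S)-2-[2-(1,3-dioxan-2-yl)ethyl]-1,3-dimethyl-4-oxo-3-[(1E)-prop-1-en-1-yl]cyclopentane-1-carboxylate | O1CCCOC1CC[C@H]2[C@@](/C=C/C)(C)C(=O)C[C@@]2(C)C(=O)OC | intermediate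
14 | methyl (1R,2S,3S)-1,3-dimethyl-4-oxo-2-(3-oxopropyl)-3-[(1E)-prop-1-en-1-yl]cyclopentane-1-carboxylate | O=CCC[C@H]2[C@@](/C=C/C)(C)C(=O)C[C@@]2(C)C(=O)OC | intermediate
15 | methyl 4-ethenyl-5-hydroxy-1,3a-dimethyl-3-oxooctahydro-1H-indene-1-carboxylate; 3a-CH3 trans to 7a-H, ester cis to 3a-CH3, epimers at C4 and C5 of the indane (C9 and C8) | C=CC1C(O)CC[C@H]2[C@@]1(C)C(=O)C[C@@]2(C)C(=O)OC | intermediate
16 | 15 carrying 9-borabicyclo[3.3.1]nonan-9-yl on C12 and as the borinate on the C8 oxygen | B1(C2CCCC1CCC2)CCC3C(OB4C5CCCC4CCC5)CC[C@H]6[C@@]3(C)C(=O)C[C@@]6(C)C(=O)OC | intermediate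
17 | methyl 5-hydroxy-4-(2-hydroxyethyl)-1,3a-dimethyl-3-oxooctahydro-1H-indene-1-carboxylate, stereochemistry as in 15 | OCCC1C(O)CC[C@H]2[C@@]1(C)C(=O)C[C@@]2(C)C(=O)OC | intermediate
18 | methyl 4-{2-[tert-butyl(diphenyl)silyl]oxyethyl}-5-hydroxy-1,3a-dimethyl-3-oxooctahydro-1H-indene-1-carboxylate, stereochemistry as in 15 | CC(C)(C)[Si](c3ccccc3)(c4ccccc4)OCCC1C(O)CC[C@H]2[C@@]1(C)C(=O)C[C@@]2(C)C(=O)OC | intermediate
19 | methyl 4-{2-[tert-butyl(diphenyl)silyl]oxyethyl}-1,3a-dimethyl-3,5-dioxooctahydro-1H-indene-1-carboxylate, C9 epimerisable, other centres as in 15 | CC(C)(C)[Si](c3ccccc3)(c4ccccc4)OCCC1C(=O)CC[C@H]2[C@@]1(C)C(=O)C[C@@]2(C)C(=O)OC | intermediate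
20 | methyl (1R,3aS,4R,7aS)-4-{2-[tert-butyl(diphenyl)silyl]oxyethyl}-1,3a-dimethyl-5-methylidene-3-oxooctahydro-1H-indene-1-carboxylate (4R,5S,9R,10S in target numbering) | CC(C)(C)[Si](c3ccccc3)(c4ccccc4)OCC[C@@H]1C(=C)CC[C@H]2[C@@]1(C)C(=O)C[C@@]2(C)C(=O)OC | intermediate
21 | trimethylsilyldiazomethane | C[Si](C)(C)C=[N+]=[N-] | starting material
22 | 23 carrying a trimethylsilyl group on C2 (position 3 of the decalin), either C2 epimer | CC(C)(C)[Si](c3ccccc3)(c4ccccc4)OCC[C@@H]1C(=C)CC[C@H]2[C@@]1(C)C(=O)C([Si](C)(C)C)C[C@@]2(C)C(=O)OC | intermediate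
23 | methyl (1R,4aS,5R,8aS)-5-{2-[tert-butyl(diphenyl)silyl]oxyethyl}-1,4a-dimethyl-6-methylidene-4-oxodecahydronaphthalene-1-carboxylate | CC(C)(C)[Si](c3ccccc3)(c4ccccc4)OCC[C@@H]1C(=C)CC[C@H]2[C@@]1(C)C(=O)CC[C@@]2(C)C(=O)OC | intermediate
24 | methyl (1R,4S,4aS,5R,8aS)-5-{2-[tert-butyl(diphenyl)silyl]oxyethyl}-4-hydroxy-1,4a-dimethyl-6-methylidenedecahydronaphthalene-1-carboxylate | CC(C)(C)[Si](c3ccccc3)(c4ccccc4)OCC[C@@H]1C(=C)CC[C@H]2[C@@]1(C)[C@@H](O)CC[C@@]2(C)C(=O)OC | intermediate
25 | methyl (1R,4S,4aS,5R,8aS)-4-(acetyloxy)-5-{2-[tert-butyl(diphenyl)silyl]oxyethyl}-1,4a-dimethyl-6-methylidenedecahydronaphthalene-1-carboxylate | CC(C)(C)[Si](c3ccccc3)(c4ccccc4)OCC[C@@H]1C(=C)CC[C@H]2[C@@]1(C)[C@@H](OC(C)=O)CC[C@@]2(C)C(=O)OC | intermediate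
26 | methyl (1R,4S,4aS,5R,8aS)-4-(acetyloxy)-5-(2-hydroxyethyl)-1,4a-dimethyl-6-methylidenedecahydronaphthalene-1-carboxylate | OCC[C@@H]1C(=C)CC[C@H]2[C@@]1(C)[C@@H](OC(C)=O)CC[C@@]2(C)C(=O)OC | intermediate
27 | methyl (1R,4S,4aS,5R,8aS)-4-(acetyloxy)-1,4a-dimethyl-6-methylidene-5-(2-oxoethyl)decahydronaphthalene-1-carboxylate | O=CC[C@@H]1C(=C)CC[C@H]2[C@@]1(C)[C@@H](OC(C)=O)CC[C@@]2(C)C(=O)OC | intermediate
28 | 2-(triphenyl-λ5-phosphanylidene)propanal | CC(C=O)=P(c1ccccc1)(c1ccccc1)c1ccccc1 | starting material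
29 | methyl (1R,4S,4aS,5R,8aS)-4-(acetyloxy)-1,4a-dimethyl-5-[(2E)-3-methyl-4-oxobut-2-en-1-yl]-6-methylidenedecahydronaphthalene-1-carboxylate | O=C/C(C)=C/C[C@@H]1C(=C)CC[C@H]2[C@@]1(C)[C@@H](OC(C)=O)CC[C@@]2(C)C(=O)OC | intermediate
30 | methyl (1R,4S,4aS,5R,8aS)-4-(acetyloxy)-1,4a-dimethyl-6-methylidene-5-[(2E)-3-methylpenta-2,4-dien-1-yl]decahydronaphthalene-1-carboxylate (1S,4R,5S,9R,10S in target numbering) | C=C/C(C)=C/C[C@@H]1C(=C)CC[C@H]2[C@@]1(C)[C@@H](OC(C)=O)CC[C@@]2(C)C(=O)OC | target

Total step count: 20. Longest linear sequence: 20 steps (from 1).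

Steps most likely to fail

1. Step 14 (key step). What may go wrong: the diazo carbon may fail to add to the doubly shielded C1 carbonyl, or migration of quaternary C10 may compete with that of C3 and move the carbonyl away from C10. Fallback, setting out from 20 and returning at 23: Corey–Chaykovsky methylenation of 20 with dimethylsulfonium methylide (Me3SI, KOtBu, DMSO/THF) should give the C1 spiro-oxirane F1. Azide opening at the oxirane methylene (NaN3, NH4Cl, DMF, 70 °C) should give azido alcohol F2, and Staudinger reduction (PPh3, THF/H2O) amino alcohol F3. Nitrosation (NaNO2, aq. AcOH, 0 °C) should then trigger a Tiffeneau–Demjanov ring enlargement in which the less substituted C3 migrates, giving 23 directly.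

2. Step 9. What may go wrong: the ene reaction of a 1,2-disubstituted alkene whose reacting carbon is neopentyl may be slow, so that chloride capture of the developing C11 cation or self-condensation of the aldehyde takes over. Fallback, setting out from 13 and returning at 15: allylic oxidation of the propenyl methyl group of 13 (SeO2 cat., t-BuOOH, CH2Cl2) should give the (E)-allylic alcohol F4. Acetal hydrolysis (2 M HCl, THF) should give hydroxy aldehyde F5, and Appel bromination (CBr4, PPh3, CH2Cl2, 0 °C) allylic bromide F6. An intramolecular Barbier allylation (Zn dust, THF/aq. NH4Cl), in which the allylzinc attacks the C8 aldehyde through its γ-carbon C9 in a six-membered cyclic transition state, should then give 15.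

3. Step 6. What may go wrong: building the quaternary centre between C5 and the ester may be slow, so that 1,2-addition, reduction or attack at C3 competes. Fallback, setting out from 9 and returning at 12: NaBH4 reduction of the ketone of 9 (MeOH, 0 °C) should give alcohol F7 as C1 epimers, and silylation (Et3SiCl, imidazole, DMF) silyl ether F8. Ester enolate methylation (LiN(iPr)2, THF, −78 °C; MeI), the electrophile entering anti to the C5 arm, should give F9. Desilylation (Bu4NF, THF) to F10 and Dess–Martin oxidation of the C1 alcohol then give 12.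

Further compounds
F1 | step 14 | C1 spiro-oxirane of 20 (CH2–O bridging C1), C1 configuration immaterial | CC(C)(C)[Si](c3ccccc3)(c4ccccc4)OCC[C@@H]1C(=C)CC[C@H]2[C@@]1(C)C5(CO5)C[C@@]2(C)C(=O)OC
F2 | step 14 | C1 tertiary alcohol of the hydrindane bearing an azidomethyl group on C1 | CC(C)(C)[Si](c3ccccc3)(c4ccccc4)OCC[C@@H]1C(=C)CC[C@H]2[C@@]1(C)C(O)(CN=[N+]=[N-])C[C@@]2(C)C(=O)OC
F3 | step 14 | C1 tertiary alcohol of the hydrindane bearing an aminomethyl group on C1 | CC(C)(C)[Si](c3ccccc3)(c4ccccc4)OCC[C@@H]1C(=C)CC[C@H]2[C@@]1(C)C(O)(CN)C[C@@]2(C)C(=O)OC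
F4 | step 9 | 13 with the propenyl methyl oxidised to CH2OH, (E)-3-hydroxyprop-1-enyl on C10 | O1CCCOC1CC[C@H]2[C@@](/C=C/CO)(C)C(=O)C[C@@]2(C)C(=O)OC
F5 | step 9 | hydroxy aldehyde, F4 with the dioxane hydrolysed to the C8 aldehyde | O=CCC[C@H]2[C@@](/C=C/CO)(C)C(=O)C[C@@]2(C)C(=O)OC
F6 | step 9 | allylic bromide, F5 with CH2OH replaced by CH2Br | O=CCC[C@H]2[C@@](/C=C/CBr)(C)C(=O)C[C@@]2(C)C(=O)OC
F7 | step 6 | C1 alcohol of 9 (C1 epimers) | O1CCCOC1CC[C@H]2[C@@](CC=C)(C)C(O)C[C@@H]2C(=O)OC
F8 | step 6 | triethylsilyl ether of F7 | O1CCCOC1CC[C@H]2[C@@](CC=C)(C)C(O[Si](CC)(CC)CC)C[C@@H]2C(=O)OC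
F9 | step 6 | F8 methylated at C4, methyl trans to the C5 arm | O1CCCOC1CC[C@H]2[C@@](CC=C)(C)C(O[Si](CC)(CC)CC)C[C@@]2(C)C(=O)OC
F10 | step 6 | C1 alcohol of 12 (C1 epimers) | O1CCCOC1CC[C@H]2[C@@](CC=C)(C)C(O)C[C@@]2(C)C(=O)OC
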